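## Analysis of the target

Target 17 is 2-(2,4-dihydroxy-6-pentylphenoxy)-4-methoxy-6-pentanoylbenzoic acid, a diaryl ether of two benzene rings with no stereocentre, so any stereocentre that appears on the way is transient. Ring A carries the ether oxygen at C1', hydroxyls at C2' and C4' and the pentyl chain at C6', which makes it a 5-pentylresorcinol oxygenated at the carbon between one hydroxyl and the chain. Ring B is a benzoic acid with three contiguous substituents (aryloxy at C2, carboxyl at C1, pentanoyl at C6) and a methoxy group at C4. The sensitive parts are the free resorcinol, which oxidises in air under base, the enolisable ketone, and the 2-acylbenzoic acid unit, which has a ring tautomer and whose esters invite Dieckmann-type closures. The difficulty is twofold: the ether oxygen sits between two ortho substituents on ring A and next to the carboxyl on ring B, so a direct aryl–oxygen coupling would be crowded, and three phenolic oxygens must end up differentiated, two free and one methylated. The strategy rests on the pattern around C1': an oxygen-bearing carbon with an oxygenated neighbour at C2', a second oxygen at C4' and an alkyl group at C6' is what a malonate carbon (C1', with C2' as one ester carbonyl) gives when it is joined to a four-carbon ynone (C6', C5', C4', C3'). It follows that C1' may enter the synthesis as the tetrahedral central carbon of an aryloxymalonate already attached to the ring B oxygen, with ring A assembled around that carbon afterwards.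

## Retrosynthetic reasoning

**17 back to 15 (via 16).** Ring A of 17 is read as the doubly enolised form of a cyclohexenedione. Putting a carboxyl back on C1' gives keto diacid 16 and its methyl ester 15. The bond cut in the forward sense is C1'–carboxyl. This is chosen because a quaternary C1' with one surplus ester is exactly what a malonate leaves behind, and its loss aromatises ring A without any oxidant. The forward step has to hydrolyse a hindered ester without opening the dione ring.

**15 back to 12 and 13.** The bonds C1'–C6' and C2'–C3' are cut. These are the two ring bonds with a natural polarity: C1' is a malonate carbanion and C6' the β-carbon of ynone 13, while C3' is a methyl ketone enolate and C2' an ester carbonyl. Cutting the aryl ether bond at C1' instead would demand a coupling of a 2,6-disubstituted phenol. The chosen cut builds ring A on an ether oxygen that is already in place and generates both ring A hydroxyls from carbonyl groups, so ring A never needs a protecting group. The forward reaction must alkylate at carbon, then acylate at carbon, while ring B stays inert. For that reason 12 carries ring B as the free acid, which becomes a carboxylate under the basic conditions.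

**12 back to 9 and 10 (via 11).** The free acid of 12 is uncovered from benzyl ester 11 by hydrogenolysis, which leaves the two methyl esters alone. The alkyl carbon–oxygen bond between the phenol oxygen and the malonate carbon is then cut to phenol 9 and bromomalonate 10. The ester is needed only for this etherification, because a free carboxylate would compete with the phenoxide.

**9 back to 7 (via 8).** The benzyl ester comes from acid 8, and the free C2 hydroxyl of 8 from dimethyl ether 7. The C2 methoxy group is the only one with an ortho carbonyl, so chelation-directed demethylation breaks the symmetry inherited from the starting material at a late and reliable point.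

**7 back to 5 (via 6).** The ketone and the acid of 7 are traced to lactone 5, which differs by one oxidation level at the benzylic carbon. The lactone is a stable, easily purified form of hydroxy acid 4. The forward step opens it with base to carboxylate 6 and oxidises the carbinol in the same basic medium, where the carboxylate cannot close again.

**5 back to 3 (via 4).** The C1–carboxyl bond is cut to aryl bromide 3. The bromine marks the one ring position that must carry the carboxyl, and halogen–lithium exchange followed by carboxylation and lactonisation of 4 delivers 5.

**3 back to 1 (via 2).** The carbinol–butyl bond of 3 is cut to aldehyde 2 and a four-carbon organomagnesium nucleophile, and the carbon–bromine bond of 2 to the symmetric aldehyde 1. Electrophilic bromination of 1 takes place next to the formyl group, which fixes the 1,2,3-relationship of ring B at the outset.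

## Alternatives that were turned down

**Alternative 1: ring B and the lactone by [2+2+2] cycloaddition.**
- Disconnection: ring B is cut at C2–C3, C4–C5 and C6–C1, which leads back to the ester-tethered 1,6-diyne A2 and methoxyethyne A3.
- Forward key step: a divalent ruthenium cyclopentadienyl-type complex would join A2 with A3. This closes ring B and the five-membered lactone at once and gives phthalide A1. Lactone opening, oxidation and removal of the benzyl ethers would then lead to 17.
- For it: it is stronger than the chosen route on ring B. The whole contiguous triad appears in one catalytic, neutral step, whereas the chosen route needs several classical steps for it.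
- Against it: A2 is an aryl ynol ether of a propiolate, a sensitive push–pull alkyne that must be made from a fully protected ring A phenol. The orientation of A3 (methoxy at C4 and not at C3) is not secured by the substrate. The lactone-to-keto-acid adjustment on A1 is still required afterwards.
- Comparison: the chosen strategy offers a ring A that needs no protecting group and an ether linkage made by a simple alkylation.

**Alternative 2: aryne carbometalation and carboxylation.**
- Disconnection: the C6–acyl and C1–carboxyl bonds of ring B are cut, which leads back to iodoaryl sulfonate A5 and 2-butyl-1,3-dithiane A6.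
- Forward key step: halogen–magnesium exchange on A5 would release the aryne across C1–C6. The dithiane A6, used as its 2-lithio derivative, would attack at C6, and the resulting C1 aryl anion would be carboxylated to give acid A4. Dithiane hydrolysis and debenzylation would finish.
- For it: it is stronger than the chosen route in setting the acyl and carboxyl groups in one pot, with the aryloxy group directing the regiochemistry, and it avoids the phthalide redox detour.
- Against it: the crowded diaryl ether must already exist in A5, which is the hardest bond of the molecule to make by coupling. The anion of A6 is tertiary, bulky and basic, a poor partner for an aryne. Sulfur removal from A4 followed by catalytic debenzylation lengthens the end game.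
- Comparison: the chosen strategy never forms an aryl–oxygen bond and creates ring A last from two cheap components.

**Alternative 3: ring A by cyclobutenone–siloxyalkyne benzannulation.**
- Disconnection: ring A is cut at C2'–C3', C4'–C5' and C1'–C2', which leads back to 4-aryloxycyclobutenone A8 and (triisopropylsilyloxy)ethyne A9.
- Forward key step: heating A8 with A9 would pass through a vinylketene, a [2+2] adduct and a 6π closure to phenol A7.
- For it: like the chosen route it grows ring A on the ether oxygen. It is stronger on two points: the conditions are neutral, so ring B can stay an ester, and the two ring A oxygens emerge differentiated.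
- Against it: that differentiation is not needed here. A8 is a 4-heteroatom-substituted cyclobutenone with no easy access. A9 needs its own preparation. The end game from A7 must remove a silyl group and saponify a di-ortho-substituted methyl benzoate, which is slow.
- Comparison: the chosen strategy uses a purchasable ynone and a malonate, and it carries the carboxyl group free through the key step.

Key step: step 9

Remark on the chemistry: the 2-acylbenzoic acids 7, 8 and 12 are drawn as open keto acids. They may rest as their 3-hydroxyphthalide ring tautomers, which give the same carboxylates and esters under the basic conditions used. All stereocentres of intermediates are racemic and are removed before the target.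

## Route

**Step 1**
Reactants: 1 3,5-dimethoxybenzaldehyde
Product: 2 2-bromo-3,5-dimethoxybenzaldehyde
Conditions: NBS (1.05 equiv), MeCN, 0 °C → rt
Reagents that add atoms: N-bromosuccinimide, O=C1CCC(=O)N1Br
Why: Electrophilic aromatic bromination; the position next to the formyl group is para to one methoxy and ortho to the other, while the position between the two methoxy groups is shielded, so monobromination there should dominate.

**Step 2**
Reactants: 2 2-bromo-3,5-dimethoxybenzaldehyde
Product: 3 racemic 1-(2-bromo-3,5-dimethoxyphenyl)pentan-1-ol
Conditions: n-BuMgCl (1.2 equiv), THF, 0 °C; 1 M HCl, 0 °C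
Reagents that add atoms: n-butylmagnesium chloride, CCCC[Mg]Cl
Why: Grignard 1,2-addition to the aldehyde; the aryl bromide does not exchange with the magnesium reagent at 0 °C, and the new carbinol centre is formed as a racemate that step 4 later erases.

**Step 3**
Reactants: 3 racemic 1-(2-bromo-3,5-dimethoxyphenyl)pentan-1-ol
Product: 5 racemic 3-butyl-5,7-dimethoxy-2-benzofuran-1(3H)-one, via hydroxy acid 4 (not isolated)
Conditions: n-BuLi (2.2 equiv), THF, −78 °C; CO2 (gas), −78 °C → rt; 2 M HCl, rt
Reagents that add atoms: carbon dioxide, O=C=O
Why: The first equivalent of n-BuLi forms the alkoxide and the second performs bromine–lithium exchange (Parham-type); the aryllithium is carboxylated, and acidification lets hydroxy acid 4 close to the five-membered lactone.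

**Step 4**
Reactants: 5 racemic 3-butyl-5,7-dimethoxy-2-benzofuran-1(3H)-one
Product: 7 2,4-dimethoxy-6-pentanoylbenzoic acid, via sodium hydroxy carboxylate 6 (not isolated)
Conditions: NaOH (3 equiv), H2O/t-BuOH, 70 °C; KMnO4 (0.8 equiv), 0 °C → rt; filter; HCl to pH 2
Reagents that add atoms: sodium hydroxide, [Na+].[OH-]
Why: Saponification opens the lactone to carboxylate 6, which cannot relactonise in base; alkaline KMnO4 oxidation of the secondary benzylic alcohol then gives the ketone and removes the stereocentre.

**Step 5**
Reactants: 7 2,4-dimethoxy-6-pentanoylbenzoic acid
Product: 8 2-hydroxy-4-methoxy-6-pentanoylbenzoic acid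
Conditions: BCl3 (3 equiv), CH2Cl2, −78 → 0 °C; H2O
Reagents that add atoms: none
Why: Chelation-controlled Lewis acid demethylation; boron held on the carboxyl oxygen reaches only the ortho methoxy group, whose methyl is taken by chloride, while the C4 methoxy has no neighbouring carbonyl and should survive at or below 0 °C.

**Step 6**
Reactants: 8 2-hydroxy-4-methoxy-6-pentanoylbenzoic acid
Product: 9 benzyl 2-hydroxy-4-methoxy-6-pentanoylbenzoate
Conditions: BnBr (1.1 equiv), KHCO3 (1.2 equiv), DMF, rt
Reagents that add atoms: benzyl bromide, BrCc1ccccc1
Why: SN2 O-alkylation of the carboxylate; KHCO3 ionises only the carboxylic acid and leaves the hydrogen-bonded phenol protonated, and alkylation of a 2-acylbenzoate under base gives the open normal ester.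

**Step 7**
Reactants: 9 benzyl 2-hydroxy-4-methoxy-6-pentanoylbenzoate; 10 dimethyl bromomalonate
Product: 11 benzyl 2-[(1,3-dimethoxy-1,3-dioxopropan-2-yl)oxy]-4-methoxy-6-pentanoylbenzoate
Conditions: K2CO3 (1.5 equiv), 10 (1.1 equiv), acetone, rt
Reagents that add atoms: none
Why: Williamson ether synthesis; the phenoxide displaces bromide from the doubly activated carbon, and a mild carbonate base at room temperature with near-stoichiometric 10 should keep the product malonate from closing onto the twisted benzyl ester.

**Step 8**
Reactants: 11 benzyl 2-[(1,3-dimethoxy-1,3-dioxopropan-2-yl)oxy]-4-methoxy-6-pentanoylbenzoate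
Product: 12 2-[(1,3-dimethoxy-1,3-dioxopropan-2-yl)oxy]-4-methoxy-6-pentanoylbenzoic acid
Conditions: H2 (1 atm), Pd/C (10% w/w), EtOAc, rt, stopped after one equivalent of H2
Reagents that add atoms: none
Why: Catalytic hydrogenolysis of the benzyl ester; the methyl esters and aryl ethers are inert, and the aryl ketone should be reduced much more slowly under these conditions.

**Step 9**
Reactants: 12 2-[(1,3-dimethoxy-1,3-dioxopropan-2-yl)oxy]-4-methoxy-6-pentanoylbenzoic acid; 13 non-3-yn-2-one
Product: 15 racemic 2-{[1-(methoxycarbonyl)-2,4-dioxo-6-pentylcyclohex-5-en-1-yl]oxy}-4-methoxy-6-pentanoylbenzoic acid, via Michael adduct 14 (not isolated)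
Conditions: NaOMe (3.2 equiv), MeOH, 0 °C; 13 (1.3 equiv) added slowly; rt → reflux; cold 1 M HCl to pH 2–3
Reagents that add atoms: none
Why: NaOMe first forms the ring B carboxylate and then the aryloxymalonate anion, which is the only stabilised carbanion present and has a single acidic hydrogen, so it adds exactly once to the β-carbon of ynone 13 (C1'–C6' bond) and protonation of the allenolate gives enone 14. The closest known reaction type is the Michael–Claisen annulation of malonate esters with conjugated enones and ynones that is used for 5-alkylresorcinols. The E and Z isomers of 14 interconvert through reversible methoxide addition and the extended dienolate, and in the Z isomer the methyl ketone enolate reaches one ester carbonyl and closes the six-membered carbocycle by a 6-exo-trig Claisen condensation (C2'–C3' bond) with loss of methoxide. The new 1,3-dione is deprotonated at once, and this enolate is the thermodynamic sink that draws the reversible steps forward. The step needs C-alkylation before C-acylation, and C-acylation rather than O-acylation: the first follows from the much higher acidity of the malonate hydrogen over any ketone hydrogen, the second from the fact that the O-acylated enol lactone is an activated ester that methoxide reopens, whereas the C-acylated dione leaves the equilibrium as its enolate. Ring B is shielded by its own charge, since a carboxylate is attacked neither by the malonate anion (no benzofuranone) nor by the pentanoyl enolate (no indanedione), and methyl esters in methanol make ester exchange invisible. The quaternary C1' is formed without a controlling element, as a racemate, which does not matter because step 10 removes it.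

**Step 10**
Reactants: 15 racemic 2-{[1-(methoxycarbonyl)-2,4-dioxo-6-pentylcyclohex-5-en-1-yl]oxy}-4-methoxy-6-pentanoylbenzoic acid
Product: 17 2-(2,4-dihydroxy-6-pentylphenoxy)-4-methoxy-6-pentanoylbenzoic acid (target), via keto diacid 16 (not isolated)
Conditions: NaOH (5 equiv), H2O/MeOH, 50 °C, under N2; HCl to pH 1, 40 °C
Reagents that add atoms: none
Why: Saponification of the remaining ester takes place while the ring carbonyls are masked as the dione enolate; on acidification β-keto acid 16 decarboxylates through the usual cyclic transition state and the dione enolises to the aromatic resorcinol, which erases the C1' stereocentre.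

## Compound list

1 | 3,5-dimethoxybenzaldehyde | COc1cc(OC)cc(C=O)c1 | starting material
2 | 2-bromo-3,5-dimethoxybenzaldehyde | O=Cc1cc(OC)cc(OC)c1Br | intermediate
3 | racemic 1-(2-bromo-3,5-dimethoxyphenyl)pentan-1-ol | CCCCC(O)c1cc(OC)cc(OC)c1Br | intermediate
4 | racemic 2-(1-hydroxypentyl)-4,6-dimethoxybenzoic acid (not isolated) | CCCCC(O)c1cc(OC)cc(OC)c1C(=O)O | intermediate
5 | racemic 3-butyl-5,7-dimethoxy-2-benzofuran-1(3H)-one | CCCCC1OC(=O)c2c(OC)cc(OC)cc12 | intermediate
6 | racemic sodium 2-(1-hydroxypentyl)-4,6-dimethoxybenzoate (not isolated) | CCCCC(O)c1cc(OC)cc(OC)c1C(=O)[O-].[Na+] | intermediate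
7 | 2,4-dimethoxy-6-pentanoylbenzoic acid | CCCCC(=O)c1cc(OC)cc(OC)c1C(=O)O | intermediate
8 | 2-hydroxy-4-methoxy-6-pentanoylbenzoic acid | CCCCC(=O)c1cc(OC)cc(O)c1C(=O)O | intermediate
9 | benzyl 2-hydroxy-4-methoxy-6-pentanoylbenzoate | CCCCC(=O)c1cc(OC)cc(O)c1C(=O)OCc1ccccc1 | intermediate
10 | dimethyl bromomalonate | COC(=O)C(Br)C(=O)OC | starting material
11 | benzyl 2-[(1,3-dimethoxy-1,3-dioxopropan-2-yl)oxy]-4-methoxy-6-pentanoylbenzoate | CCCCC(=O)c1cc(OC)cc(OC(C(=O)OC)C(=O)OC)c1C(=O)OCc1ccccc1 | intermediate
12 | 2-[(1,3-dimethoxy-1,3-dioxopropan-2-yl)oxy]-4-methoxy-6-pentanoylbenzoic acid | CCCCC(=O)c1cc(OC)cc(OC(C(=O)OC)C(=O)OC)c1C(=O)O | intermediate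
13 | non-3-yn-2-one | CCCCCC#CC(C)=O | starting material
14 | 2-{[1,3-dimethoxy-1,3-dioxo-2-(2-oxonon-3-en-4-yl)propan-2-yl]oxy}-4-methoxy-6-pentanoylbenzoic acid (E/Z mixture, not isolated) | CCCCCC(=CC(C)=O)C(C(=O)OC)(C(=O)OC)Oc1cc(OC)cc(C(=O)CCCC)c1C(=O)O | intermediate
15 | racemic 2-{[1-(methoxycarbonyl)-2,4-dioxo-6-pentylcyclohex-5-en-1-yl]oxy}-4-methoxy-6-pentanoylbenzoic acid | CCCCCC1=CC(=O)CC(=O)C1(C(=O)OC)Oc1cc(OC)cc(C(=O)CCCC)c1C(=O)O | intermediate
16 | racemic 1-(2-carboxy-5-methoxy-3-pentanoylphenoxy)-2,4-dioxo-6-pentylcyclohex-5-ene-1-carboxylic acid (not isolated) | CCCCCC1=CC(=O)CC(=O)C1(C(=O)O)Oc1cc(OC)cc(C(=O)CCCC)c1C(=O)O | intermediate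
17 | 2-(2,4-dihydroxy-6-pentylphenoxy)-4-methoxy-6-pentanoylbenzoic acid | CCCCCc1cc(O)cc(O)c1Oc1cc(OC)cc(C(=O)CCCC)c1C(=O)O | target

## Step count and least certain steps

Total: 10 steps. Longest linear sequence: 10 steps, from 1 to 17; 10 enters at step 7 and 13 at step 9.

**Step 9 (key step).** The hindered tertiary carbanion may add too slowly, so that conjugate addition of methoxide to the ynone and base-induced self-condensation of the ynone use up the acceptor. The sequence may also stall after the Michael addition if the alkene geometry does not equilibrate, leaving the ketone enolate out of reach of the ester. Early loss of the spare ester by methoxide attack would be harmless, because it leads straight to the ring A phenoxide of the target.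

Fallback: from 12, the acceptor is changed to the base-stable (E)-non-3-en-2-one (CCCCC/C=C/C(C)=O), the classical partner of this annulation, whose sp3 adduct has no geometry problem. NaOMe in MeOH at reflux should give the saturated dione ester 2-{[1-(methoxycarbonyl)-2,4-dioxo-6-pentylcyclohexyl]oxy}-4-methoxy-6-pentanoylbenzoic acid F1 as a mixture of diastereomers. NaOH and then acid, as in step 10, should remove the ester and give 2-[(2,4-dioxo-6-pentylcyclohexyl)oxy]-4-methoxy-6-pentanoylbenzoic acid F2. Aerobic dehydrogenation with Pd(O2CCF3)2, 2-(dimethylamino)pyridine and TsOH under O2 in DMSO at 80 °C would then aromatise ring A, and the sequence comes back to the route at 17.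

**Step 7.** Once formed, the aryloxymalonate is itself acidic. Its anion may close onto the neighbouring benzyl ester in a Dieckmann-type cyclisation, or take bromine from a second molecule of 10.

Fallback: from 9, the oxygen–carbon bond is made without any base by insertion of the carbenoid from dimethyl diazomalonate (COC(=O)C(=[N+]=[N-])C(=O)OC) into the phenol O–H bond, with Rh2(OAc)4 (1 mol%) in toluene at 80 °C. No carbanion is generated, and the sequence returns at 11 without a new intermediate.

**Step 10.** Hydroxide may attack a ring carbonyl instead of the hindered ester, leading to retro-Claisen fission of ring A, or the ester may resist hydrolysis at temperatures the resorcinol tolerates.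

Fallback: from 15, the methyl group rather than the carbonyl is attacked. LiCl in wet DMSO at 130 °C (Krapcho dealkoxycarbonylation) cleaves the O–methyl bond, the carboxylate loses CO2 in the hot medium, and the ring aromatises, which returns directly to 17 without a new intermediate.

**Step 4.** Over-oxidation by KMnO4 may occur, either degradation of the electron-rich ring or cleavage at the enolisable ketone. Incomplete oxidation followed by relactonisation on acidification is also possible.

Fallback: from 3, the oxidation is done before the carboxyl group exists. MnO2 in CH2Cl2 should give 1-(2-bromo-3,5-dimethoxyphenyl)pentan-1-one F3. Ethylene glycol and TsOH in toluene with removal of water should give 2-(2-bromo-3,5-dimethoxyphenyl)-2-butyl-1,3-dioxolane F4. n-BuLi in THF at −78 °C followed by CO2 should give 2-(2-butyl-1,3-dioxolan-2-yl)-4,6-dimethoxybenzoic acid F5. Aqueous HCl in THF then removes the ketal, and the sequence returns at 7.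

## Further compounds

F1 | step 9 | 2-{[1-(methoxycarbonyl)-2,4-dioxo-6-pentylcyclohexyl]oxy}-4-methoxy-6-pentanoylbenzoic acid (racemic, mixture of diastereomers) | CCCCCC1CC(=O)CC(=O)C1(C(=O)OC)Oc1cc(OC)cc(C(=O)CCCC)c1C(=O)O
F2 | step 9 | 2-[(2,4-dioxo-6-pentylcyclohexyl)oxy]-4-methoxy-6-pentanoylbenzoic acid (racemic, mixture of diastereomers) | CCCCCC1CC(=O)CC(=O)C1Oc1cc(OC)cc(C(=O)CCCC)c1C(=O)O
F0 | step 7 | none | none
F0 | step 10 | none | none
F3 | step 4 | 1-(2-bromo-3,5-dimethoxyphenyl)pentan-1-one | CCCCC(=O)c1cc(OC)cc(OC)c1Br
F4 | step 4 | 2-(2-bromo-3,5-dimethoxyphenyl)-2-butyl-1,3-dioxolane | CCCCC1(OCCO1)c1cc(OC)cc(OC)c1Br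
F5 | step 4 | 2-(2-butyl-1,3-dioxolan-2-yl)-4,6-dimethoxybenzoic acid | CCCCC1(OCCO1)c1cc(OC)cc(OC)c1C(=O)O
A1 | alternative 1 | racemic 7-[2,4-bis(benzyloxy)-6-pentylphenoxy]-3-butyl-5-methoxy-2-benzofuran-1(3H)-one | CCCCCc1cc(OCc2ccccc2)cc(OCc2ccccc2)c1Oc1cc(OC)cc2c1C(=O)OC2CCCC
A2 | alternative 1 | racemic hept-1-yn-3-yl 3-[2,4-bis(benzyloxy)-6-pentylphenoxy]prop-2-ynoate | CCCCC(C#C)OC(=O)C#COc1c(CCCCC)cc(OCc2ccccc2)cc1OCc1ccccc1
A3 | alternative 1 | methoxyethyne | COC#C
A4 | alternative 2 | 2-[2,4-bis(benzyloxy)-6-pentylphenoxy]-6-(2-butyl-1,3-dithian-2-yl)-4-methoxybenzoic acid | CCCCCc1cc(OCc2ccccc2)cc(OCc2ccccc2)c1Oc1cc(OC)cc(C2(CCCC)SCCCS2)c1C(=O)O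
A5 | alternative 2 | 3-[2,4-bis(benzyloxy)-6-pentylphenoxy]-2-iodo-5-methoxyphenyl 4-chlorobenzenesulfonate | CCCCCc1cc(OCc2ccccc2)cc(OCc2ccccc2)c1Oc1cc(OC)cc(OS(=O)(=O)c2ccc(Cl)cc2)c1I
A6 | alternative 2 | 2-butyl-1,3-dithiane | CCCCC1SCCCS1
A7 | alternative 3 | methyl 2-[2-hydroxy-6-pentyl-4-(triisopropylsilyloxy)phenoxy]-4-methoxy-6-pentanoylbenzoate | CCCCCc1cc(O[Si](C(C)C)(C(C)C)C(C)C)cc(O)c1Oc1cc(OC)cc(C(=O)CCCC)c1C(=O)OC
A8 | alternative 3 | racemic methyl 4-methoxy-2-[(4-oxo-2-pentylcyclobut-2-en-1-yl)oxy]-6-pentanoylbenzoate | CCCCCC1=CC(=O)C1Oc1cc(OC)cc(C(=O)CCCC)c1C(=O)OC
A9 | alternative 3 | (triisopropylsilyloxy)ethyne | C#CO[Si](C(C)C)(C(C)C)C(C)C
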